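The route rests on disconnecting the bond between the acyclic quaternary carbon and its tertiary oxygen. Zerovalent palladium with a chiral diamide bisphosphine and catalytic triethylborane opens both epimers of a 2-alkyl-2-vinyloxirane with 4-methoxybenzyl alcohol and fixes the (R) quaternary carbon in one stereoconvergent operation. The step exploits the substitution pattern of that carbon: one oxygen, a one-carbon arm (later the formyl group), a two-carbon arm (later the enol acetate) and a single alkyl chain, which is the branched oxygen-bearing terminus of a vinyloxirane-derived π-allyl. The precursor is the oxirane, epimeric at its ring carbon, carrying the finished chain with the (S)-trimethylcyclohexene ring from resolved alpha-ionone.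

Key step: step 9

Assumption: the (S,S) antipode of the DACH-phenyl Trost ligand is taken as the one that gives the (R) ether; this is a model-based expectation to be confirmed on the first run, and the (R,R) ligand is used instead, with nothing else changed, should the sense be opposite.

Step 1
Reactants: 1 racemic alpha-ionone
Product: 2 (S)-alpha-ionone
Conditions: preparative SFC on amylose tris(3,5-dimethylphenylcarbamate), CO2/iPrOH, 35 °C; levorotatory antipode collected
Reagents that add atoms: none
Why: Resolution by chromatography on a chiral stationary phase separates the antipodes without touching the base-sensitive doubly allylic stereocentre, and the (S) antipode is recognised by its negative rotation, opposite to that of the known (R)-(+) compound.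

Step 2
Reactants: 2 (S)-alpha-ionone
Product: 3 (S)-dihydro-alpha-ionone
Conditions: Cu(OAc)2·H2O (cat.), 1,2-bis(diphenylphosphino)benzene (cat.), (EtO)2MeSiH, tBuOH, toluene, rt
Reagents that add atoms: none
Why: Phosphine-ligated CuH formed in situ adds hydride to the enone in the 1,4 sense and tBuOH protonates the copper enolate (Stryker-type conjugate reduction), while the isolated trisubstituted ring alkene is no acceptor and the neutral conditions leave the ring stereocentre unchanged.

Step 3
Reactants: 3 (S)-dihydro-alpha-ionone; 4 triethyl phosphonoacetate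
Product: 5 (S,E)-ethyl ester (ethyl alpha-monocyclofarnesoate)
Conditions: NaH, THF, 0 °C → 50 °C; (Z) ester removed by chromatography
Reagents that add atoms: none
Why: Horner–Wadsworth–Emmons olefination of the methyl ketone by the sodium phosphonate gives the trisubstituted enoate with the (E) isomer expected to predominate, because the longer chain prefers to lie anti to the ester, and the (Z) ester is separable on silica.

Step 4
Reactants: 5 (S,E)-ethyl ester
Product: 6 (S,E)-allylic alcohol
Conditions: iBu2AlH (2.3 equiv), CH2Cl2, −78 → 0 °C; aq. potassium sodium tartrate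
Reagents that add atoms: none
Why: iBu2AlH reduces the conjugated ester at the carbonyl group only (hydride reduction of an ester to the primary alcohol), leaving both alkenes and the (E) geometry untouched.

Step 5
Reactants: 6 (S,E)-allylic alcohol
Product: 7 (S,E)-allylic bromide
Conditions: CBr4, PPh3, CH2Cl2, 0 °C; used at once
Reagents that add atoms: carbon tetrabromide, BrC(Br)(Br)Br
Why: Appel bromination displaces the alkoxyphosphonium ion by bromide in an SN2 step under neutral conditions, which should avoid allylic transposition and loss of the (E) geometry.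

Step 6
Reactants: 7 (S,E)-allylic bromide; 8 N-methoxy-N-methylacetamide
Product: 9 Weinreb amide
Conditions: 8 (1.5 equiv), LiN(iPr)2, THF, −78 °C; then 7, −78 → −20 °C
Reagents that add atoms: none
Why: The lithium enolate of the acetamide, kept at −78 °C where it is stable, is C-alkylated by the reactive primary allylic bromide in an SN2 reaction (amide enolate alkylation), and the excess of enolate limits dialkylation.

Step 7
Reactants: 9 Weinreb amide; 10 chloroiodomethane
Product: 11 alpha-chloromethyl ketone
Conditions: 10 (excess), MeLi·LiBr added last, THF, −78 °C; sat. aq. NH4Cl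
Reagents that add atoms: none
Why: Chloromethyllithium formed by iodine–lithium exchange in the presence of the amide adds only once, because the chelated tetrahedral adduct survives until the quench (Weinreb ketone synthesis with a carbenoid), and the alkenes are inert.

Step 8
Reactants: 11 alpha-chloromethyl ketone; 12 vinylmagnesium bromide
Product: 14 2-alkyl-2-vinyloxirane (both oxirane epimers), via chlorohydrin 13 (not isolated)
Conditions: THF, −78 °C; then MeOH, 2 M aq. NaOH, 0 °C → rt; chromatography on Et3N-deactivated silica
Reagents that add atoms: none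
Why: Grignard 1,2-addition to the ketone is faster than attack at the C–Cl bond, and the chlorohydrin closes by intramolecular Williamson etherification (3-exo-tet) once hydroxide is added; the oxirane carbon forms without stereocontrol, which is harmless because step 9 is stereoconvergent.

Step 9
Reactants: 14 2-alkyl-2-vinyloxirane (both oxirane epimers); 15 4-methoxybenzyl alcohol
Product: 16 (R)-tertiary 4-methoxybenzyl ether with free primary alcohol
Conditions: Pd2(dba)3·CHCl3 (1 mol %), (S,S)-DACH-phenyl Trost ligand (3 mol %), Et3B (2 mol %), 15 (1.2 equiv), CH2Cl2, rt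
Reagents that add atoms: none
Why: Zerovalent palladium ionises the allylic C–O bond of each oxirane epimer to alkoxide-bearing π-allyl complexes that interconvert by π-σ-π exchange through the unsubstituted CH2 terminus faster than they are trapped, while triethylborane joins the alkoxide and 15 in a borate that hands the benzylic oxygen to the neighbouring tertiary terminus. The closest known reaction is the Tsuji–Trost-type dynamic kinetic asymmetric addition of alcohols to 2-methyl- and 2-alkyl-2-vinyloxiranes with a trialkylborane co-catalyst. No ring is closed; the strained oxirane is opened, which drives the ionisation. The new quaternary stereocentre is set by the chiral pocket of the ligand alone, so both epimers of 14 converge on (R) and the remote (S) ring centre has no influence. The step needs branched regioselectivity, secured by the boron tether to the adjacent alkoxide, and face selectivity independent of substrate configuration, secured by the unsubstituted allyl terminus that permits fast equilibration. The two trisubstituted alkenes carry no leaving group and stay inert to the catalyst.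

Step 10
Reactants: 16 (R)-tertiary 4-methoxybenzyl ether with free primary alcohol
Product: 18 (R)-1,4-diol, via organoborane 17 (not isolated)
Conditions: 9-BBN (3 equiv), THF, 0 °C → rt; then 3 M aq. NaOH, 30% H2O2, 0 °C → rt
Reagents that add atoms: hydrogen peroxide, OO
Why: 9-BBN hydroborates only the monosubstituted vinyl group, with boron on the terminal carbon, and ignores the two trisubstituted alkenes (anti-Markovnikov hydroboration–oxidation), and alkaline peroxide replaces boron by hydroxyl without change at the quaternary centre.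

Step 11
Reactants: 18 (R)-1,4-diol
Product: 19 (R)-2-alkoxy succinaldehyde
Conditions: (COCl)2, DMSO, CH2Cl2, −78 °C; Et3N, −78 → −30 °C; cold aq. NaH2PO4/Na2HPO4 (pH 7); crude product used directly
Reagents that add atoms: none
Why: Swern oxidation turns both hydroxyls into alkoxysulfonium ions before base is added, so the 1,4-diol goes to the dialdehyde without a lactol that could be oxidised to a lactone, and the cold quench keeps base contact of the β-alkoxy aldehyde short.

Step 12
Reactants: 19 (R)-2-alkoxy succinaldehyde
Product: 20 (E)-enol acetate aldehyde, tertiary 4-methoxybenzyl ether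
Conditions: Ac2O, Et3N, DMAP (cat.), CH2Cl2, rt; minor (Z) isomer removed by chromatography
Reagents that add atoms: acetic anhydride, CC(=O)OC(C)=O
Why: Only the CH2–CHO arm can enolise, since the other formyl group sits on the quaternary carbon, so amine-mediated enolisation and O-acetylation by the acetylpyridinium ion (enol acetylation) should give the enol acetate, with (E) favoured because the (Z) position is crowded by the fully substituted carbon.

Step 13
Reactants: 20 (E)-enol acetate aldehyde, tertiary 4-methoxybenzyl ether
Product: 21 tertiary alpha-hydroxy aldehyde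
Conditions: DDQ, CH2Cl2/aq. NaH2PO4/Na2HPO4 (pH 7), 0 °C; used promptly
Reagents that add atoms: none
Why: DDQ oxidises the electron-rich 4-methoxybenzyl ether through a charge-transfer complex to an oxocarbenium ion that water hydrolyses (oxidative benzyl ether cleavage), while the enol acetate, the aldehyde and the trisubstituted alkenes are not electron-rich enough to react at 0 °C under buffered conditions.

Step 14
Reactants: 21 tertiary alpha-hydroxy aldehyde
Product: 22 target CNP0244145.1
Conditions: Ac2O, DMAP, Et3N, CH2Cl2, rt
Reagents that add atoms: acetic anhydride, CC(=O)OC(C)=O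
Why: DMAP-catalysed acylation (Steglich-type nucleophilic catalysis) acetylates the tertiary hydroxyl through the acetylpyridinium ion, and since no enolisable aldehyde is left the new acetate cannot be lost by β-elimination and the quaternary centre is untouched.

Compound list
1 | racemic alpha-ionone, (E)-4-(2,6,6-trimethylcyclohex-2-en-1-yl)but-3-en-2-one | CC(=O)/C=C/C1C(C)=CCCC1(C)C | starting material
2 | (S)-alpha-ionone | CC(=O)/C=C/[C@@H]1C(C)=CCCC1(C)C | intermediate
3 | (S)-dihydro-alpha-ionone, 4-[(1S)-2,6,6-trimethylcyclohex-2-en-1-yl]butan-2-one | CC(=O)CC[C@@H]1C(C)=CCCC1(C)C | intermediate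
4 | triethyl phosphonoacetate | CCOC(=O)CP(=O)(OCC)OCC | starting material
5 | ethyl (2E)-3-methyl-5-[(1S)-2,6,6-trimethylcyclohex-2-en-1-yl]pent-2-enoate | CCOC(=O)/C=C(\C)CC[C@@H]1C(C)=CCCC1(C)C | intermediate
6 | (2E)-3-methyl-5-[(1S)-2,6,6-trimethylcyclohex-2-en-1-yl]pent-2-en-1-ol | OC/C=C(\C)CC[C@@H]1C(C)=CCCC1(C)C | intermediate
7 | (1S)-1-[(3E)-5-bromo-3-methylpent-3-en-1-yl]-2,6,6-trimethylcyclohex-2-ene | BrC/C=C(\C)CC[C@@H]1C(C)=CCCC1(C)C | intermediate
8 | N-methoxy-N-methylacetamide | CON(C)C(C)=O | starting material
9 | (4E)-N-methoxy-N,5-dimethyl-7-[(1S)-2,6,6-trimethylcyclohex-2-en-1-yl]hept-4-enamide | CON(C)C(=O)CC/C=C(\C)CC[C@@H]1C(C)=CCCC1(C)C | intermediate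
10 | chloroiodomethane | ClCI | starting material
11 | (5E)-1-chloro-6-methyl-8-[(1S)-2,6,6-trimethylcyclohex-2-en-1-yl]oct-5-en-2-one | ClCC(=O)CC/C=C(\C)CC[C@@H]1C(C)=CCCC1(C)C | intermediate
12 | vinylmagnesium bromide | C=C[Mg]Br | starting material
13 | (6E)-3-(chloromethyl)-7-methyl-9-[(1S)-2,6,6-trimethylcyclohex-2-en-1-yl]nona-1,6-dien-3-ol, both C3 epimers, formed as its magnesium alkoxide | C=CC(O)(CCl)CC/C=C(\C)CC[C@@H]1C(C)=CCCC1(C)C | intermediate
14 | 2-ethenyl-2-[(3E)-4-methyl-6-[(1S)-2,6,6-trimethylcyclohex-2-en-1-yl]hex-3-en-1-yl]oxirane, both epimers at the oxirane carbon | C=CC1(CC/C=C(\C)CC[C@@H]2C(C)=CCCC2(C)C)CO1 | intermediate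
15 | 4-methoxybenzyl alcohol | COc1ccc(CO)cc1 | starting material
16 | (2R,5E)-2-ethenyl-2-[(4-methoxybenzyl)oxy]-6-methyl-8-[(1S)-2,6,6-trimethylcyclohex-2-en-1-yl]oct-5-en-1-ol | C=C[C@@](CO)(CC/C=C(\C)CC[C@@H]1C(C)=CCCC1(C)C)OCc1ccc(OC)cc1 | intermediate
17 | adduct of 16 with two 9-borabicyclo[3.3.1]nonane units, B-alkyl at the former vinyl terminus and O-boryl at the primary oxygen | C1CCC2CCCC1B2CC[C@@](COB1C2CCCC1CCC2)(CC/C=C(\C)CC[C@@H]1C(C)=CCCC1(C)C)OCc1ccc(OC)cc1 | intermediate
18 | (2R)-2-[(4-methoxybenzyl)oxy]-2-[(3E)-4-methyl-6-[(1S)-2,6,6-trimethylcyclohex-2-en-1-yl]hex-3-en-1-yl]butane-1,4-diol | OCC[C@@](CO)(CC/C=C(\C)CC[C@@H]1C(C)=CCCC1(C)C)OCc1ccc(OC)cc1 | intermediate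
19 | (2R)-2-[(4-methoxybenzyl)oxy]-2-[(3E)-4-methyl-6-[(1S)-2,6,6-trimethylcyclohex-2-en-1-yl]hex-3-en-1-yl]butanedial | O=CC[C@@](C=O)(CC/C=C(\C)CC[C@@H]1C(C)=CCCC1(C)C)OCc1ccc(OC)cc1 | intermediate
20 | (1E,3R,6E)-3-formyl-3-[(4-methoxybenzyl)oxy]-7-methyl-9-[(1S)-2,6,6-trimethylcyclohex-2-en-1-yl]nona-1,6-dien-1-yl acetate | CC(=O)O/C=C/[C@@](C=O)(CC/C=C(\C)CC[C@@H]1C(C)=CCCC1(C)C)OCc1ccc(OC)cc1 | intermediate
21 | (1E,3R,6E)-3-formyl-3-hydroxy-7-methyl-9-[(1S)-2,6,6-trimethylcyclohex-2-en-1-yl]nona-1,6-dien-1-yl acetate | CC(=O)O/C=C/[C@@](C=O)(CC/C=C(\C)CC[C@@H]1C(C)=CCCC1(C)C)O | intermediate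
22 | CNP0244145.1, (1E,3R,6E)-3-formyl-7-methyl-9-[(1S)-2,6,6-trimethylcyclohex-2-en-1-yl]nona-1,6-diene-1,3-diyl diacetate | CC(=O)O/C=C/[C@@](C=O)(CC/C=C(\C)CC[C@@H]1C(C)=CCCC1(C)C)OC(C)=O | target

Total step count: 14
Longest linear sequence: 14 steps (1 to 22)

Steps most likely to fail

Step 12. The enolate of the β-alkoxy aldehyde may expel the benzylic alkoxide (E1cB) faster than it is O-acetylated, a loss made easier by the second formyl group on the alkoxy-bearing carbon, and the enol ester may form with poor (E) selectivity. The fallback sets out from 16 and rejoins the route at 20, without passing through a dialdehyde. The primary hydroxyl of 16 is silylated (TBSCl, imidazole, DMF) to the silyl ether F1. 9-BBN followed by NaOH/H2O2 gives the primary alcohol F2. Dess–Martin periodinane with NaHCO3 gives the mono-aldehyde F3, whose alkoxy-bearing carbon carries no carbonyl group and is therefore less prone to elimination. Ac2O, Et3N and DMAP give the enol acetate F4. Buffered HF·pyridine frees the neopentyl alcohol F5, and Dess–Martin periodinane oxidises it to 20.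

Step 14. Acylation of the hindered tertiary hydroxyl, deactivated by the adjacent formyl group, may be slow enough for base-induced alpha-ketol rearrangement or loss of the enol ester to take over. The fallback sets out from 21 and rejoins at 22 by a redox detour. NaBH4 with CeCl3·7H2O in MeOH at −78 °C reduces the formyl group to give the 1,2-diol F6. Et3SiCl and imidazole silylate only the primary hydroxyl, giving the triethylsilyl ether F7. The tertiary hydroxyl, no longer next to a carbonyl group, is acetylated (Ac2O, DMAP, Et3N) to the tertiary acetate F8. Swern conditions then cleave and oxidise the primary triethylsilyl ether directly to the aldehyde 22, so that no free hydroxyl ever sits beside the tertiary acetate and acyl migration is excluded.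

Step 9. Equilibration of the diastereomeric π-allyl complexes may be incomplete before trapping, or attack may occur at the unsubstituted terminus, so that configurational purity at the quaternary carbon is eroded. The fallback sets out from 7 and rejoins at 16, replacing steps 6 to 9 by reagent-controlled chemistry. The dilithio derivative of 2-methylprop-2-en-1-ol (n-BuLi, TMEDA, Et2O) is alkylated at carbon by 7 to give the 2-methylidene alcohol F9. Sharpless asymmetric epoxidation (Ti(OiPr)4, L-(+)-diethyl tartrate, tBuOOH, 4 Å sieves, CH2Cl2, −20 °C), directed by the hydroxyl so that the isolated trisubstituted alkenes stay untouched, gives the (S)-epoxy alcohol F10. Silylation (TBSCl, imidazole), which also blocks the degenerate Payne rearrangement, gives the silyl ether F11. Excess dimethylsulfonium methylide (Me3SI, n-BuLi, THF) opens the oxirane at its CH2 group and loses dimethyl sulfide to give the tertiary vinyl carbinol F12. Bu4NF gives the vinyl diol F13. 4-Methoxybenzaldehyde dimethyl acetal with PPTS gives the 4-methoxybenzylidene acetal F14. iBu2AlH then opens the acetal at the less hindered primary oxygen and leaves the 4-methoxybenzyl group on the tertiary oxygen, which is 16.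

Further compounds
F1 | step 12 | tert-butyldimethylsilyl ether of 16 at the primary oxygen | C=C[C@@](CO[Si](C)(C)C(C)(C)C)(CC/C=C(\C)CC[C@@H]1C(C)=CCCC1(C)C)OCc1ccc(OC)cc1
F2 | step 12 | primary alcohol from hydroboration of F1 | OCC[C@@](CO[Si](C)(C)C(C)(C)C)(CC/C=C(\C)CC[C@@H]1C(C)=CCCC1(C)C)OCc1ccc(OC)cc1
F3 | step 12 | mono-aldehyde from F2 | O=CC[C@@](CO[Si](C)(C)C(C)(C)C)(CC/C=C(\C)CC[C@@H]1C(C)=CCCC1(C)C)OCc1ccc(OC)cc1
F4 | step 12 | (E)-enol acetate silyl ether | CC(=O)O/C=C/[C@@](CO[Si](C)(C)C(C)(C)C)(CC/C=C(\C)CC[C@@H]1C(C)=CCCC1(C)C)OCc1ccc(OC)cc1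
F5 | step 12 | (E)-enol acetate with free neopentyl alcohol and tertiary 4-methoxybenzyl ether | CC(=O)O/C=C/[C@@](CO)(CC/C=C(\C)CC[C@@H]1C(C)=CCCC1(C)C)OCc1ccc(OC)cc1
F6 | step 14 | 1,2-diol from reduction of 21 | CC(=O)O/C=C/[C@@](CO)(CC/C=C(\C)CC[C@@H]1C(C)=CCCC1(C)C)O
F7 | step 14 | primary triethylsilyl ether of F6 | CC(=O)O/C=C/[C@@](CO[Si](CC)(CC)CC)(CC/C=C(\C)CC[C@@H]1C(C)=CCCC1(C)C)O
F8 | step 14 | tertiary acetate of F7 | CC(=O)O/C=C/[C@@](CO[Si](CC)(CC)CC)(CC/C=C(\C)CC[C@@H]1C(C)=CCCC1(C)C)OC(C)=O
F9 | step 9 | 2-[(3E)-4-methyl-6-[(1S)-2,6,6-trimethylcyclohex-2-en-1-yl]hex-3-en-1-yl]prop-2-en-1-ol | C=C(CO)CC/C=C(\C)CC[C@@H]1C(C)=CCCC1(C)C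
F10 | step 9 | [(2S)-2-[(3E)-4-methyl-6-[(1S)-2,6,6-trimethylcyclohex-2-en-1-yl]hex-3-en-1-yl]oxiran-2-yl]methanol | OC[C@@]1(CC/C=C(\C)CC[C@@H]2C(C)=CCCC2(C)C)CO1
F11 | step 9 | tert-butyldimethylsilyl ether of F10 (same spatial arrangement) | CC(C)(C)[Si](C)(C)OC[C@@]1(CC/C=C(\C)CC[C@@H]2C(C)=CCCC2(C)C)CO1
F12 | step 9 | (R)-tertiary vinyl carbinol with primary silyl ether | C=C[C@@](CO[Si](C)(C)C(C)(C)C)(CC/C=C(\C)CC[C@@H]1C(C)=CCCC1(C)C)O
F13 | step 9 | (2R,5E)-2-ethenyl-6-methyl-8-[(1S)-2,6,6-trimethylcyclohex-2-en-1-yl]oct-5-ene-1,2-diol | C=C[C@@](CO)(CC/C=C(\C)CC[C@@H]1C(C)=CCCC1(C)C)O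
F14 | step 9 | (4R)-4-ethenyl-2-(4-methoxyphenyl)-4-[(3E)-4-methyl-6-[(1S)-2,6,6-trimethylcyclohex-2-en-1-yl]hex-3-en-1-yl]-1,3-dioxolane, both acetal epimers | C=C[C@]1(CC/C=C(\C)CC[C@@H]2C(C)=CCCC2(C)C)COC(c2ccc(OC)cc2)O1
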